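**Plan**

1. Numbering: ring A is the 3,4,5-trimethoxyphenyl ring, C7 its benzylic CH(OH), C8 the CH bearing the aryloxy group, C9 the CH2OAc carbon; ring B is the 4-allyl-2,6-dimethoxyphenyl ring.
2. The retrosynthesis cuts first the acetyl–O9 ester bond, then the O–CH3 bond on C4 of ring A, and last, in one operation, the C8–O(ring B) ether bond and the C7–OH bond. This leads back to sinapyl alcohol, 4-allyl-2,6-dimethoxyphenol and water.
3. Feature that allows the last cut: C8 is bonded to the phenolic oxygen of ring B, and C7, para to the C4 oxygen of ring A, carries a hydroxyl, so the C7–C8 unit is the hydrate of a ring A para-quinone methide. Each ring has methoxy groups on both carbons ortho to that oxygen and ring B has allyl on its para carbon, so only the ring B oxygen and C8 are open to radical coupling.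
4. Forward: no ring is formed. The two C6–C3 units are joined in step 1 (O–C8 coupling, then water onto C7), the ring A phenol is methylated in step 2 and O9 is acetylated in step 3.
5. Stereochemistry: C8 arises racemic in the radical coupling and C7 from water addition under substrate control only, so the threo pair is freed from the erythro pair by chromatography at the end of step 2. The 7R,8R enantiomer is then selected by the lipase kinetic resolution that installs the acetate.

Key step: step 1

Assumption: Burkholderia cepacia lipase is taken to acetylate the 7R,8R enantiomer of the threo diol faster than the 7S,8S one; if the preference is the reverse, the fallback given for step 3 supplies the same enantiomer.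

**Route**

Step 1
Reactants: 1 sinapyl alcohol; 2 4-allyl-2,6-dimethoxyphenol
Product: 4 threo-2-(4-allyl-2,6-dimethoxyphenoxy)-1-(4-hydroxy-3,5-dimethoxyphenyl)propane-1,3-diol (racemic; 7R,8R enantiomer drawn), via quinone methide 3 (not isolated)
Conditions: 2 (4 equiv), Ag2O (1.5 equiv), acetone–H2O 10:1, rt, dark, 1 added over 6 h; filter; aq HCl to pH 3, rt; SiO2 (excess 2 recovered; threo and erythro triols collected together)
Reagents that add atoms: water, O
Why: Ag2O removes one electron and one proton from each phenol; the radical of 1 has spin density at C8 and that of 2 on its oxygen, so their combination forms the ring B O–C8 bond and leaves ring A as quinone methide 3. Water then adds to C7 of 3 in an acid-assisted 1,6-addition that restores aromatic ring A and forms the C7–OH bond. The closest known reaction type is the dehydrogenative cross-coupling of a monolignol with a phenol to an arylglycerol beta-aryl ether by way of a quinone methide. No ring is closed. C8 is set without control in the radical combination (hence racemic) and C7 by the face of 3 that water attacks, biased only by the adjacent C8 centre, so threo 4 should form together with its erythro (7R,8S/7S,8R) diastereomer, which may well be the larger share because a 2,6-dimethoxyphenoxy group at C8 tends to favour erythro addition; the two are carried together into step 2. The step needs O–C8 regioselectivity, secured by the methoxy groups on both ortho carbons of each phenol and the allyl group on the para carbon of ring B, and cross- over homo-coupling, secured by slow addition of 1 to an excess of 2, whose oxidation potential is close to that of 1.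

Step 2
Reactants: 4 threo phenol (racemic), used as the mixture with its erythro diastereomer that step 1 delivers
Product: 5 threo-2-(4-allyl-2,6-dimethoxyphenoxy)-1-(3,4,5-trimethoxyphenyl)propane-1,3-diol (racemic; 7R,8R enantiomer drawn)
Conditions: MeI (1.5 equiv), K2CO3 (2 equiv), acetone, reflux; SiO2 chromatography (erythro methyl ether removed)
Reagents that add atoms: iodomethane, CI
Why: Williamson ether synthesis, in which K2CO3 ionises only the ring A phenol and not the two alcohols, the phenoxide displaces iodide from MeI by an SN2 reaction and no stereocentre is formed or disturbed, so the erythro contaminant is methylated in the same way and the two non-phenolic diols are then separated on silica to leave threo 5.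

Step 3
Reactants: 5 threo diol (racemic)
Product: 6 (2R,3R)-2-(4-allyl-2,6-dimethoxyphenoxy)-3-hydroxy-3-(3,4,5-trimethoxyphenyl)propyl acetate (7R,8R; the target)
Conditions: Burkholderia cepacia lipase (immobilised), vinyl acetate (3 equiv), t-BuOMe, 30 °C, stopped short of half conversion; SiO2
Reagents that add atoms: vinyl acetate, C=COC(C)=O
Why: Lipase-catalysed transesterification used as a kinetic resolution, known for the primary hydroxyl of arylglycerol beta-aryl ethers: the acetyl-enzyme accepts only the unhindered C9 hydroxyl, the enantiomer of 5 whose C8 centre fits the active site (7R,8R by the assumption above) is acetylated faster, no stereocentre is created, the vinyl alcohol released tautomerises to acetaldehyde so the acyl transfer cannot reverse, and the unreacted 7S,8S diol is removed by chromatography.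

**Compound list**

1 | sinapyl alcohol, 4-[(E)-3-hydroxyprop-1-enyl]-2,6-dimethoxyphenol (commercial) | COc1cc(/C=C/CO)cc(OC)c1O | starting material
2 | 4-allyl-2,6-dimethoxyphenol (commercial) | C=CCc1cc(OC)c(O)c(OC)c1 | starting material
3 | 4-[2-(4-allyl-2,6-dimethoxyphenoxy)-3-hydroxypropylidene]-2,6-dimethoxycyclohexa-2,5-dien-1-one, the ring A quinone methide (racemic; drawn with the C8 configuration that becomes 8R in 4) | C=CCc1cc(OC)c(O[C@H](CO)C=C2C=C(OC)C(=O)C(OC)=C2)c(OC)c1 | intermediate (not isolated)
4 | threo-2-(4-allyl-2,6-dimethoxyphenoxy)-1-(4-hydroxy-3,5-dimethoxyphenyl)propane-1,3-diol (racemic; 1R,2R = 7R,8R drawn) | C=CCc1cc(OC)c(O[C@H](CO)[C@H](O)c2cc(OC)c(O)c(OC)c2)c(OC)c1 | intermediate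
5 | threo-2-(4-allyl-2,6-dimethoxyphenoxy)-1-(3,4,5-trimethoxyphenyl)propane-1,3-diol (racemic; 1R,2R = 7R,8R drawn) | C=CCc1cc(OC)c(O[C@H](CO)[C@H](O)c2cc(OC)c(OC)c(OC)c2)c(OC)c1 | intermediate
6 | (2R,3R)-2-(4-allyl-2,6-dimethoxyphenoxy)-3-hydroxy-3-(3,4,5-trimethoxyphenyl)propyl acetate (7R,8R) | C=CCc1cc(OC)c(O[C@H](COC(C)=O)[C@H](O)c2cc(OC)c(OC)c(OC)c2)c(OC)c1 | target

Total step count: 3
Longest linear sequence: 3 steps (1 and 2 to 6)

**Steps most likely to fail**

1. Step 1. The sinapyl radical may dimerise through C8–C8 instead of meeting the ring B radical. The ring B phenoxyl radical may disproportionate to its allylidene quinone methide. The phenolic product may be oxidised further, 2 may add to C7 in place of water, and water may add to 3 mainly on the erythro face.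
 Fallback: the C7–C8 bond is made instead by an auxiliary-controlled aldol reaction. It sets out from 2 and comes back at 5, now as the single 7R,8R enantiomer. 2 is O-alkylated with bromoacetic acid (NaH, THF, reflux) to (4-allyl-2,6-dimethoxyphenoxy)acetic acid F1. Pivaloyl chloride and Et3N (THF, −20 °C) convert F1 into the pivaloyl mixed anhydride F2, which acylates lithiated (S)-4-benzyl-1,3-oxazolidin-2-one at its less hindered carbonyl to give the N-acyl oxazolidinone F3. F3 is enolised with Bu2BOTf and i-Pr2NEt (CH2Cl2, −78 to 0 °C) and treated with 3,4,5-trimethoxybenzaldehyde to give the Evans syn aldol adduct F4; syn in the chain corresponds to threo. NaBH4 in THF–H2O then removes the auxiliary reductively and gives 5. Step 3 then serves only to acetylate O9.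

2. Step 3. The lipase may discriminate the enantiomers poorly, or in the opposite sense, at a stereocentre that bears an aryloxy group. Acetyl may also migrate from O9 to O7 during isolation.
 Fallback: the enantiomers are separated after a non-enzymatic acetylation. It sets out from 5 and comes back at 6. Racemic 5 is acetylated at the primary hydroxyl with acetyl chloride and 2,4,6-collidine (CH2Cl2, −78 °C), which gives 6 together with its mirror image, the 7S,8S acetate F5. Preparative HPLC on an amylose tris(3,5-dimethylphenylcarbamate) phase separates the two.

3. Step 2. The threo and erythro diols may fail to separate cleanly on silica.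
 Fallback: the diastereomers are separated as cyclic acetals. It sets out from 5 while still mixed with its erythro diastereomer and comes back at 5. 2,2-Dimethoxypropane and pyridinium p-toluenesulfonate in acetone convert 5 into the cis acetonide F6 and the erythro diol into the trans acetonide F7. The two 1,3-dioxanes differ in shape more than the diols do and are separated on silica. F6 is then hydrolysed with 80% aqueous acetic acid at rt to return 5.

Further compounds
F1 | step 1 | (4-allyl-2,6-dimethoxyphenoxy)acetic acid | C=CCc1cc(OC)c(OCC(=O)O)c(OC)c1
F2 | step 1 | (4-allyl-2,6-dimethoxyphenoxy)acetic pivalic anhydride | C=CCc1cc(OC)c(OCC(=O)OC(=O)C(C)(C)C)c(OC)c1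
F3 | step 1 | (4S)-4-benzyl-3-[(4-allyl-2,6-dimethoxyphenoxy)acetyl]-1,3-oxazolidin-2-one | C=CCc1cc(OC)c(OCC(=O)N2[C@@H](Cc3ccccc3)COC2=O)c(OC)c1
F4 | step 1 | (4S)-4-benzyl-3-[(2S,3R)-2-(4-allyl-2,6-dimethoxyphenoxy)-3-hydroxy-3-(3,4,5-trimethoxyphenyl)propanoyl]-1,3-oxazolidin-2-one | C=CCc1cc(OC)c(O[C@H](C(=O)N2[C@@H](Cc3ccccc3)COC2=O)[C@H](O)c4cc(OC)c(OC)c(OC)c4)c(OC)c1
F5 | step 3 | (2S,3S)-2-(4-allyl-2,6-dimethoxyphenoxy)-3-hydroxy-3-(3,4,5-trimethoxyphenyl)propyl acetate (7S,8S) | C=CCc1cc(OC)c(O[C@@H](COC(C)=O)[C@@H](O)c2cc(OC)c(OC)c(OC)c2)c(OC)c1
F6 | step 2 | cis-5-(4-allyl-2,6-dimethoxyphenoxy)-2,2-dimethyl-4-(3,4,5-trimethoxyphenyl)-1,3-dioxane (racemic; 4R,5R drawn) | C=CCc1cc(OC)c(O[C@@H]2COC(C)(C)O[C@@H]2c3cc(OC)c(OC)c(OC)c3)c(OC)c1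
F7 | step 2 | trans-5-(4-allyl-2,6-dimethoxyphenoxy)-2,2-dimethyl-4-(3,4,5-trimethoxyphenyl)-1,3-dioxane (racemic; 4S,5R drawn) | C=CCc1cc(OC)c(O[C@@H]2COC(C)(C)O[C@H]2c3cc(OC)c(OC)c(OC)c3)c(OC)c1
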